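**Retrosynthetic overview**
1. The arene is bought; the only ring formed is the 19-membered lactam (N–C1, step 17), after which the arene dimethyl ether is converted to the hydroquinone.
2. C3–C4 comes from a Sonogashira coupling of a C4 alkyne with (E)-3-iodo-2-methylacrylic acid followed by cis-reduction; C6–C7 and C14–C15 both come from the same allenylstannane (syn propargylation, used twice).
3. C8=C9 comes from cross-metathesis with methacrolein; C10–C11 from a (Z)-crotylboration (10,11-syn, 11,12-anti).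
4. Key bond C11–C12 (the 1,2-dioxygenated pair, both carbons carbonyl-level electrophiles): the C12 alkyne is turned into a (Z)-enol benzoate and hydroformylated enantioselectively. C12 reacts as a nucleophilic α-benzoyloxyalkyl–rhodium and CO/H2 serves as the formyl anion equivalent.
5. Ring order: macrolactam only.

Assumption: ansamycin numbering is used (C1 amide carbonyl, C15 benzylic carbon, C16–C21 arene), so the target is 6S,7R,10S,11R,12S,14S,15R with 2E,4Z,8E; compounds 1, 4, 10, 13 and 19 are taken as catalogue chemicals.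

**Route**

Step 1
Reactants: 1 but-3-yn-2-ol
Product: 2 but-3-yn-2-yl methanesulfonate
Conditions: MsCl, Et3N, CH2Cl2, −78 °C
Reagents that add atoms: methanesulfonyl chloride, CS(=O)(=O)Cl
Why: O-sulfonylation (mesylation) occurs at oxygen, so the carbinol stereocentre is untouched.

Step 2
Reactants: 2 but-3-yn-2-yl methanesulfonate
Product: 3 tributyl(buta-1,2-dien-1-yl)stannane
Conditions: Bu3SnH, LiN(iPr)2, THF, 0 °C; CuBr·SMe2, −78 °C; then 2, −78 °C
Reagents that add atoms: tributyltin hydride, CCCC[SnH](CCCC)CCCC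
Why: Stannylcuprate anti-SN2' displacement of the propargylic mesylate (Marshall allenylstannane synthesis) transfers the central chirality of 2 to the allene axis.

Step 3
Reactants: 4 2-hydroxy-5-methoxy-3-nitrobenzaldehyde
Product: 5 2,5-dimethoxy-3-nitrobenzaldehyde
Conditions: MeI, K2CO3, DMF, 23 °C
Reagents that add atoms: iodomethane, CI
Why: Williamson etherification of the acidic ortho-nitrophenol.

Step 4
Reactants: 5 2,5-dimethoxy-3-nitrobenzaldehyde; 3 tributyl(buta-1,2-dien-1-yl)stannane (enantiomer chosen for the (1R,2S) product)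
Product: 6 (1R,2S)-1-(2,5-dimethoxy-3-nitrophenyl)-2-methylbut-3-yn-1-ol
Conditions: BF3·OEt2, CH2Cl2, −78 °C
Reagents that add atoms: none
Why: BF3-promoted anti-SE2' addition of the allenylstannane (Marshall propargylation) through an open antiperiplanar transition state gives the syn adduct, C14 coming from the allene axis and C15 from the syn preference.

Step 5
Reactants: 6 (1R,2S)-1-(2,5-dimethoxy-3-nitrophenyl)-2-methylbut-3-yn-1-ol
Product: 7 2,5-dimethoxy-1-[(1R,2S)-1-methoxy-2-methylbut-3-yn-1-yl]-3-nitrobenzene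
Conditions: MeOTf, 2,6-di-tert-butyl-4-methylpyridine, CH2Cl2, 0 to 23 °C
Reagents that add atoms: methyl trifluoromethanesulfonate, COS(=O)(=O)C(F)(F)F
Why: O-methylation under non-basic conditions leaves the terminal alkyne and the nitroarene alone.

Step 6
Reactants: 7 2,5-dimethoxy-1-[(1R,2S)-1-methoxy-2-methylbut-3-yn-1-yl]-3-nitrobenzene
Product: 8 (1Z,3S,4R)-4-(2,5-dimethoxy-3-nitrophenyl)-4-methoxy-3-methylbut-1-en-1-yl benzoate
Conditions: PhCO2H, [RuCl2(p-cymene)]2 (1 mol%), P(4-ClC6H4)3, DMAP, toluene, 60 °C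
Reagents that add atoms: benzoic acid, OC(=O)c1ccccc1
Why: Ruthenium-vinylidene anti-Markovnikov addition of the carboxylic acid to the terminal alkyne gives the (Z)-enol ester.

Step 7
Reactants: 8 (1Z,3S,4R)-4-(2,5-dimethoxy-3-nitrophenyl)-4-methoxy-3-methylbut-1-en-1-yl benzoate
Product: 9 (2S,4S,5R)-5-(2,5-dimethoxy-3-nitrophenyl)-5-methoxy-4-methyl-1-oxopentan-2-yl benzoate
Conditions: CO/H2 1:1 (10 bar), Rh(acac)(CO)2 (1 mol%), BisDiazaphos ligand (1.2 mol%), THF, 40 °C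
Reagents that add atoms: carbon monoxide, [C-]#[O+]
Why: Asymmetric hydroformylation of a (Z)-enol ester (Landis protocol): Rh–H adds so that rhodium sits on the oxygen-bearing C12, this aldehyde-level carbon then acts as a nucleophilic α-benzoyloxyalkyl–Rh that inserts CO (CO/H2 as formyl anion equivalent) to forge C11–C12, and the bis(diazaphospholane) ligand antipode (fixed by a Mosher check on a test run) selects the face that gives 12S.

Step 8
Reactants: 9 (2S,4S,5R)-5-(2,5-dimethoxy-3-nitrophenyl)-5-methoxy-4-methyl-1-oxopentan-2-yl benzoate; 10 2-[(2Z)-but-2-en-1-yl]-4,4,5,5-tetramethyl-1,3,2-dioxaborolane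
Product: 11 (1R,2S,4S,5R,6S)-1-(2,5-dimethoxy-3-nitrophenyl)-5-hydroxy-1-methoxy-2,6-dimethyloct-7-en-4-yl benzoate
Conditions: toluene, 4 Å MS, 23 °C; pH 7 buffer
Reagents that add atoms: none
Why: Crotylboration through a chair transition state: the (Z)-crotyl geometry gives 10,11-syn and Cornforth-type facial control by the α-benzoyloxy group gives 11,12-anti (the combination favoured for Z-crotylboronates and α-oxygenated aldehydes).

Step 9
Reactants: 11 (1R,2S,4S,5R,6S)-1-(2,5-dimethoxy-3-nitrophenyl)-5-hydroxy-1-methoxy-2,6-dimethyloct-7-en-4-yl benzoate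
Product: 12 (1R,2S,4S,5R,6S)-1-(2,5-dimethoxy-3-nitrophenyl)-1,5-dimethoxy-2,6-dimethyloct-7-en-4-yl benzoate
Conditions: MeOTf, 2,6-di-tert-butyl-4-methylpyridine, CH2Cl2, 23 °C
Reagents that add atoms: methyl trifluoromethanesulfonate, COS(=O)(=O)C(F)(F)F
Why: O-methylation with a hindered, non-nucleophilic base forms no alkoxide, so the neighbouring benzoate does not migrate.

Step 10
Reactants: 12 (1R,2S,4S,5R,6S)-1-(2,5-dimethoxy-3-nitrophenyl)-1,5-dimethoxy-2,6-dimethyloct-7-en-4-yl benzoate; 13 2-methylprop-2-enal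
Product: 14 (2E,4S,5R,6S,8S,9R)-9-(2,5-dimethoxy-3-nitrophenyl)-5,9-dimethoxy-2,4,8-trimethyl-1-oxonon-2-en-6-yl benzoate
Conditions: second-generation Hoveyda–Grubbs catalyst RuCl2(H2IMes)(=CH-2-(iPrO)C6H4) (5 mol%), 13 (10 equiv), CH2Cl2, 40 °C
Reagents that add atoms: none
Why: Olefin cross-metathesis of a terminal alkene with methacrolein gives the thermodynamically preferred (E)-trisubstituted enal.

Step 11
Reactants: 14 (2E,4S,5R,6S,8S,9R)-9-(2,5-dimethoxy-3-nitrophenyl)-5,9-dimethoxy-2,4,8-trimethyl-1-oxonon-2-en-6-yl benzoate; 3 tributyl(buta-1,2-dien-1-yl)stannane (enantiomer selected for the (3S,4R)-alcohol)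
Product: 15 (3S,4R,5E,7S,8R,9S,11S,12R)-12-(2,5-dimethoxy-3-nitrophenyl)-4-hydroxy-8,12-dimethoxy-3,5,7,11-tetramethyldodec-5-en-1-yn-9-yl benzoate
Conditions: BF3·OEt2, CH2Cl2, −78 °C
Reagents that add atoms: none
Why: Second Marshall propargylation (anti-SE2', open transition state) adds 1,2 to the α-branched enal and sets C6 from the reagent axis and C7 syn to it; the dr on an enal is the uncertainty, and the isomers are separable.

Step 12
Reactants: 15 (3S,4R,5E,7S,8R,9S,11S,12R)-12-(2,5-dimethoxy-3-nitrophenyl)-4-hydroxy-8,12-dimethoxy-3,5,7,11-tetramethyldodec-5-en-1-yn-9-yl benzoate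
Product: 18 (3S,4R,5E,7S,8R,9S,11S,12R)-12-(2,5-dimethoxy-3-nitrophenyl)-9-hydroxy-8,12-dimethoxy-3,5,7,11-tetramethyldodec-5-en-1-yn-4-yl carbamate, via N-trichloroacetyl carbamate benzoate 16 (not isolated), via carbamate benzoate 17 (not isolated)
Conditions: Cl3CC(O)NCO, CH2Cl2, 0 °C; then K2CO3, MeOH, 23 °C
Reagents that add atoms: trichloroacetyl isocyanate, O=C=NC(=O)C(Cl)(Cl)Cl
Why: Carbamoylation of the only free hydroxyl (C7) with the acyl isocyanate, then methanolysis removes the trichloroacetyl group and the C12 benzoate while the primary carbamate survives.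

Step 13
Reactants: 19 diethyl 2-methylpropanedioate
Product: 20 diethyl 2-(diiodomethyl)-2-methylpropanedioate
Conditions: NaH, CHI3, Et2O, reflux
Reagents that add atoms: iodoform, IC(I)I
Why: The malonate enolate is C-alkylated by iodoform through diiodocarbene.

Step 14
Reactants: 20 diethyl 2-(diiodomethyl)-2-methylpropanedioate
Product: 21 (2E)-3-iodo-2-methylprop-2-enoic acid
Conditions: KOH, EtOH/H2O, reflux; then HCl
Reagents that add atoms: potassium hydroxide, [K+].[OH-]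
Why: Saponification followed by decarboxylative elimination of iodide gives the (E)-iodoacrylic acid.

Step 15
Reactants: 18 (3S,4R,5E,7S,8R,9S,11S,12R)-12-(2,5-dimethoxy-3-nitrophenyl)-9-hydroxy-8,12-dimethoxy-3,5,7,11-tetramethyldodec-5-en-1-yn-4-yl carbamate; 21 (2E)-3-iodo-2-methylprop-2-enoic acid
Product: 22 (2E,6S,7R,8E,10S,11R,12S,14S,15R)-7-(carbamoyloxy)-15-(2,5-dimethoxy-3-nitrophenyl)-12-hydroxy-11,15-dimethoxy-2,6,8,10,14-pentamethylpentadeca-2,8-dien-4-ynoic acid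
Conditions: Pd(PPh3)2Cl2 (5 mol%), CuI (10 mol%), Et3N, THF, 23 °C
Reagents that add atoms: none
Why: Sonogashira coupling of the terminal alkyne with the vinyl iodide proceeds with retention of the (E) geometry.

Step 16
Reactants: 22 (2E,6S,7R,8E,10S,11R,12S,14S,15R)-7-(carbamoyloxy)-15-(2,5-dimethoxy-3-nitrophenyl)-12-hydroxy-11,15-dimethoxy-2,6,8,10,14-pentamethylpentadeca-2,8-dien-4-ynoic acid
Product: 24 (2E,4Z,6S,7R,8E,10S,11R,12S,14S,15R)-15-(3-amino-2,5-dimethoxyphenyl)-7-(carbamoyloxy)-12-hydroxy-11,15-dimethoxy-2,6,8,10,14-pentamethylpentadeca-2,4,8-trienoic acid, via nitro trienoic acid 23 (not isolated)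
Conditions: Zn dust activated by Cu(OAc)2 and AgNO3, MeOH/H2O 1:1, 45 °C; then AcOH, 23 °C
Reagents that add atoms: none
Why: Boland reduction (activated zinc) cis-reduces the conjugated alkyne to the (4Z)-alkene, and zinc in acetic acid then reduces the nitroarene to the aniline in the same pot.

Step 17
Reactants: 24 (2E,4Z,6S,7R,8E,10S,11R,12S,14S,15R)-15-(3-amino-2,5-dimethoxyphenyl)-7-(carbamoyloxy)-12-hydroxy-11,15-dimethoxy-2,6,8,10,14-pentamethylpentadeca-2,4,8-trienoic acid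
Product: 25 [(4E,6Z,8S,9R,10E,12S,13R,14S,16S,17R)-14-hydroxy-13,17,20,22-tetramethoxy-4,8,10,12,16-pentamethyl-3-oxo-2-azabicyclo[16.3.1]docosa-1(21),4,6,10,18(22),19-hexaen-9-yl] carbamate
Conditions: BOPCl, iPr2NEt, toluene, 85 °C, 1 mM, slow addition
Reagents that add atoms: none
Why: High-dilution macrolactamization through the mixed phosphinic anhydride, as used for the macbecin seco acids; the aniline outcompetes the C12 hydroxyl and the carbamate nitrogen.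

Step 18
Reactants: 25 [(4E,6Z,8S,9R,10E,12S,13R,14S,16S,17R)-14-hydroxy-13,17,20,22-tetramethoxy-4,8,10,12,16-pentamethyl-3-oxo-2-azabicyclo[16.3.1]docosa-1(21),4,6,10,18(22),19-hexaen-9-yl] carbamate
Product: 27 [(4E,6Z,8S,9R,10E,12S,13R,14S,16S,17R)-14,20,22-trihydroxy-13,17-dimethoxy-4,8,10,12,16-pentamethyl-3-oxo-2-azabicyclo[16.3.1]docosa-1(21),4,6,10,18(22),19-hexaen-9-yl] carbamate, via quinone 26 (not isolated)
Conditions: (NH4)2Ce(NO3)6, MeCN/H2O 2:1, −10 °C; then aq Na2S2O4, EtOAc, 23 °C, under Ar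
Reagents that add atoms: water, O
Why: Oxidative demethylation of the para-dimethoxy anilide to the para-quinone, then dithionite reduction to the hydroquinone, which is handled under argon.

**Compound list**
1 | but-3-yn-2-ol (one enantiomer; the SMILES omit the configuration of 1–3) | CC(O)C#C | starting material
2 | but-3-yn-2-yl methanesulfonate | CC(OS(C)(=O)=O)C#C | intermediate
3 | tributyl(buta-1,2-dien-1-yl)stannane | CCCC[Sn](CCCC)(CCCC)C([H])=C=C([H])C | intermediate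
4 | 2-hydroxy-5-methoxy-3-nitrobenzaldehyde | O=Cc1cc(OC)cc([N+](=O)[O-])c1O | starting material
5 | 2,5-dimethoxy-3-nitrobenzaldehyde | O=Cc1cc(OC)cc([N+](=O)[O-])c1OC | intermediate
6 | (1R,2S)-1-(2,5-dimethoxy-3-nitrophenyl)-2-methylbut-3-yn-1-ol | O=[N+]([O-])c1cc(OC)cc(c1OC)[C@H](O)[C@@H](C)C#C | intermediate
7 | 2,5-dimethoxy-1-[(1R,2S)-1-methoxy-2-methylbut-3-yn-1-yl]-3-nitrobenzene | O=[N+]([O-])c1cc(OC)cc(c1OC)[C@H](OC)[C@@H](C)C#C | intermediate
8 | (1Z,3S,4R)-4-(2,5-dimethoxy-3-nitrophenyl)-4-methoxy-3-methylbut-1-en-1-yl benzoate | O=[N+]([O-])c1cc(OC)cc(c1OC)[C@H](OC)[C@@H](C)/C=C\OC(=O)c2ccccc2 | intermediate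
9 | (2S,4S,5R)-5-(2,5-dimethoxy-3-nitrophenyl)-5-methoxy-4-methyl-1-oxopentan-2-yl benzoate | O=[N+]([O-])c1cc(OC)cc(c1OC)[C@H](OC)[C@@H](C)C[C@H](OC(=O)c2ccccc2)C=O | intermediate
10 | 2-[(2Z)-but-2-en-1-yl]-4,4,5,5-tetramethyl-1,3,2-dioxaborolane | C/C=C\CB1OC(C)(C)C(C)(C)O1 | starting material
11 | (1R,2S,4S,5R,6S)-1-(2,5-dimethoxy-3-nitrophenyl)-5-hydroxy-1-methoxy-2,6-dimethyloct-7-en-4-yl benzoate | O=[N+]([O-])c1cc(OC)cc(c1OC)[C@H](OC)[C@@H](C)C[C@H](OC(=O)c2ccccc2)[C@H](O)[C@@H](C)C=C | intermediate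
12 | (1R,2S,4S,5R,6S)-1-(2,5-dimethoxy-3-nitrophenyl)-1,5-dimethoxy-2,6-dimethyloct-7-en-4-yl benzoate | O=[N+]([O-])c1cc(OC)cc(c1OC)[C@H](OC)[C@@H](C)C[C@H](OC(=O)c2ccccc2)[C@H](OC)[C@@H](C)C=C | intermediate
13 | 2-methylprop-2-enal (methacrolein) | CC(=C)C=O | starting material
14 | (2E,4S,5R,6S,8S,9R)-9-(2,5-dimethoxy-3-nitrophenyl)-5,9-dimethoxy-2,4,8-trimethyl-1-oxonon-2-en-6-yl benzoate | O=[N+]([O-])c1cc(OC)cc(c1OC)[C@H](OC)[C@@H](C)C[C@H](OC(=O)c2ccccc2)[C@H](OC)[C@@H](C)/C=C(\C)C=O | intermediate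
15 | (3S,4R,5E,7S,8R,9S,11S,12R)-12-(2,5-dimethoxy-3-nitrophenyl)-4-hydroxy-8,12-dimethoxy-3,5,7,11-tetramethyldodec-5-en-1-yn-9-yl benzoate | O=[N+]([O-])c1cc(OC)cc(c1OC)[C@H](OC)[C@@H](C)C[C@H](OC(=O)c2ccccc2)[C@H](OC)[C@@H](C)/C=C(\C)[C@H](O)[C@@H](C)C#C | intermediate
16 | (3S,4R,5E,7S,8R,9S,11S,12R)-12-(2,5-dimethoxy-3-nitrophenyl)-8,12-dimethoxy-3,5,7,11-tetramethyl-4-{[(trichloroacetyl)carbamoyl]oxy}dodec-5-en-1-yn-9-yl benzoate | O=[N+]([O-])c1cc(OC)cc(c1OC)[C@H](OC)[C@@H](C)C[C@H](OC(=O)c2ccccc2)[C@H](OC)[C@@H](C)/C=C(\C)[C@H](OC(=O)NC(=O)C(Cl)(Cl)Cl)[C@@H](C)C#C | intermediate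
17 | (3S,4R,5E,7S,8R,9S,11S,12R)-4-(carbamoyloxy)-12-(2,5-dimethoxy-3-nitrophenyl)-8,12-dimethoxy-3,5,7,11-tetramethyldodec-5-en-1-yn-9-yl benzoate | O=[N+]([O-])c1cc(OC)cc(c1OC)[C@H](OC)[C@@H](C)C[C@H](OC(=O)c2ccccc2)[C@H](OC)[C@@H](C)/C=C(\C)[C@H](OC(N)=O)[C@@H](C)C#C | intermediate
18 | (3S,4R,5E,7S,8R,9S,11S,12R)-12-(2,5-dimethoxy-3-nitrophenyl)-9-hydroxy-8,12-dimethoxy-3,5,7,11-tetramethyldodec-5-en-1-yn-4-yl carbamate | O=[N+]([O-])c1cc(OC)cc(c1OC)[C@H](OC)[C@@H](C)C[C@H](O)[C@H](OC)[C@@H](C)/C=C(\C)[C@H](OC(N)=O)[C@@H](C)C#C | intermediate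
19 | diethyl 2-methylpropanedioate | CCOC(=O)C(C)C(=O)OCC | starting material
20 | diethyl 2-(diiodomethyl)-2-methylpropanedioate | CCOC(=O)C(C)(C(I)I)C(=O)OCC | intermediate
21 | (2E)-3-iodo-2-methylprop-2-enoic acid | C/C(=C\I)C(=O)O | intermediate
22 | (2E,6S,7R,8E,10S,11R,12S,14S,15R)-7-(carbamoyloxy)-15-(2,5-dimethoxy-3-nitrophenyl)-12-hydroxy-11,15-dimethoxy-2,6,8,10,14-pentamethylpentadeca-2,8-dien-4-ynoic acid | O=[N+]([O-])c1cc(OC)cc(c1OC)[C@H](OC)[C@@H](C)C[C@H](O)[C@H](OC)[C@@H](C)/C=C(\C)[C@H](OC(N)=O)[C@@H](C)C#C/C=C(\C)C(=O)O | intermediate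
23 | (2E,4Z,6S,7R,8E,10S,11R,12S,14S,15R)-7-(carbamoyloxy)-15-(2,5-dimethoxy-3-nitrophenyl)-12-hydroxy-11,15-dimethoxy-2,6,8,10,14-pentamethylpentadeca-2,4,8-trienoic acid | O=[N+]([O-])c1cc(OC)cc(c1OC)[C@H](OC)[C@@H](C)C[C@H](O)[C@H](OC)[C@@H](C)/C=C(\C)[C@H](OC(N)=O)[C@@H](C)/C=C\C=C(/C)C(=O)O | intermediate
24 | (2E,4Z,6S,7R,8E,10S,11R,12S,14S,15R)-15-(3-amino-2,5-dimethoxyphenyl)-7-(carbamoyloxy)-12-hydroxy-11,15-dimethoxy-2,6,8,10,14-pentamethylpentadeca-2,4,8-trienoic acid | Nc1cc(OC)cc(c1OC)[C@H](OC)[C@@H](C)C[C@H](O)[C@H](OC)[C@@H](C)/C=C(\C)[C@H](OC(N)=O)[C@@H](C)/C=C\C=C(/C)C(=O)O | intermediate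
25 | [(4E,6Z,8S,9R,10E,12S,13R,14S,16S,17R)-14-hydroxy-13,17,20,22-tetramethoxy-4,8,10,12,16-pentamethyl-3-oxo-2-azabicyclo[16.3.1]docosa-1(21),4,6,10,18(22),19-hexaen-9-yl] carbamate | CO[C@@H]1[C@@H](C)/C=C(\C)[C@H](OC(N)=O)[C@@H](C)/C=C\C=C(/C)C(=O)Nc2cc(OC)cc(c2OC)[C@H](OC)[C@@H](C)C[C@@H]1O | intermediate
26 | [(4E,6Z,8S,9R,10E,12S,13R,14S,16S,17R)-14-hydroxy-13,17-dimethoxy-4,8,10,12,16-pentamethyl-3,20,22-trioxo-2-azabicyclo[16.3.1]docosa-1(21),4,6,10,18-pentaen-9-yl] carbamate | CO[C@@H]1[C@@H](C)/C=C(\C)[C@H](OC(N)=O)[C@@H](C)/C=C\C=C(/C)C(=O)NC2=CC(=O)C=C(C2=O)[C@H](OC)[C@@H](C)C[C@@H]1O | intermediate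
27 | [(4E,6Z,8S,9R,10E,12S,13R,14S,16S,17R)-14,20,22-trihydroxy-13,17-dimethoxy-4,8,10,12,16-pentamethyl-3-oxo-2-azabicyclo[16.3.1]docosa-1(21),4,6,10,18(22),19-hexaen-9-yl] carbamate | CO[C@@H]1[C@@H](C)/C=C(\C)[C@H](OC(N)=O)[C@@H](C)/C=C\C=C(/C)C(=O)Nc2cc(O)cc(c2O)[C@H](OC)[C@@H](C)C[C@@H]1O | target

**Step count and risks**

Total step count: 18. Longest linear sequence: 15 (steps 1–2, 4–12, 15–18).

Most likely to fail, first: step 7. Regio- and enantiocontrol in the hydroformylation of a branched, functionalised (Z)-enol benzoate is untested at this complexity, and the α-benzoyloxy aldehyde is labile. The fallback sets out from 8 and returns at 9. Methanolysis of 8 (K2CO3, MeOH) frees (3S,4R)-4-(2,5-dimethoxy-3-nitrophenyl)-4-methoxy-3-methylbutanal F1. Catalytic enantioselective vinyl transfer (Zn(CH=CH2)2, chiral amino-alcohol ligand, toluene, 0 °C) gives (3S,5S,6R)-6-(2,5-dimethoxy-3-nitrophenyl)-6-methoxy-5-methylhex-1-en-3-ol F2. Benzoylation (BzCl, pyridine) gives (3S,5S,6R)-6-(2,5-dimethoxy-3-nitrophenyl)-6-methoxy-5-methylhex-1-en-3-yl benzoate F3. Ozonolysis (O3, CH2Cl2, −78 °C; PPh3) then delivers 9. Here C11 enters as a vinyl group that is unmasked oxidatively, and C12 is set by reagent-controlled carbonyl addition.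

Second: step 16. The one-pot cis-reduction and nitro reduction may stall at the hydroxylamine or give azoxy by-products. The fallback sets out from 18 and returns at 25, closing the ring by C–C coupling instead of lactamization. Fe and NH4Cl in EtOH/H2O at 70 °C reduce 18 to (3S,4R,5E,7S,8R,9S,11S,12R)-12-(3-amino-2,5-dimethoxyphenyl)-9-hydroxy-8,12-dimethoxy-3,5,7,11-tetramethyldodec-5-en-1-yn-4-yl carbamate F5. Acylation of the aniline with acid 21 (EDC·HCl, HOAt, CH2Cl2) gives the N-aryl (2E)-3-iodo-2-methylprop-2-enamide F6. Intramolecular Sonogashira coupling (Pd(PPh3)4, CuI, Et3N, THF, 1 mM) gives the 4,5-didehydro macrolactam F7. Zn activated by Cu(OAc)2 and AgNO3 in MeOH/H2O then gives 25.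

Third: step 10. Cross-metathesis of the allylically branched alkene with methacrolein may be sluggish. The fallback sets out from 12 and returns at 14. Ozonolysis of 12 (O3, CH2Cl2, −78 °C; PPh3) gives (2R,3R,4S,6S,7R)-7-(2,5-dimethoxy-3-nitrophenyl)-3,7-dimethoxy-2,6-dimethyl-1-oxoheptan-4-yl benzoate F4. Wittig olefination with Ph3P=C(CH3)CHO (toluene, 80 °C) gives 14 with (E) selectivity; F4 is used at once to limit epimerization at C10.

Further compounds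
F1 | step 7 | (3S,4R)-4-(2,5-dimethoxy-3-nitrophenyl)-4-methoxy-3-methylbutanal | O=[N+]([O-])c1cc(OC)cc(c1OC)[C@H](OC)[C@@H](C)CC=O
F2 | step 7 | (3S,5S,6R)-6-(2,5-dimethoxy-3-nitrophenyl)-6-methoxy-5-methylhex-1-en-3-ol | O=[N+]([O-])c1cc(OC)cc(c1OC)[C@H](OC)[C@@H](C)C[C@H](O)C=C
F3 | step 7 | (3S,5S,6R)-6-(2,5-dimethoxy-3-nitrophenyl)-6-methoxy-5-methylhex-1-en-3-yl benzoate | O=[N+]([O-])c1cc(OC)cc(c1OC)[C@H](OC)[C@@H](C)C[C@H](OC(=O)c2ccccc2)C=C
F4 | step 10 | (2R,3R,4S,6S,7R)-7-(2,5-dimethoxy-3-nitrophenyl)-3,7-dimethoxy-2,6-dimethyl-1-oxoheptan-4-yl benzoate | O=[N+]([O-])c1cc(OC)cc(c1OC)[C@H](OC)[C@@H](C)C[C@H](OC(=O)c2ccccc2)[C@H](OC)[C@@H](C)C=O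
F5 | step 16 | (3S,4R,5E,7S,8R,9S,11S,12R)-12-(3-amino-2,5-dimethoxyphenyl)-9-hydroxy-8,12-dimethoxy-3,5,7,11-tetramethyldodec-5-en-1-yn-4-yl carbamate | Nc1cc(OC)cc(c1OC)[C@H](OC)[C@@H](C)C[C@H](O)[C@H](OC)[C@@H](C)/C=C(\C)[C@H](OC(N)=O)[C@@H](C)C#C
F6 | step 16 | (3S,4R,5E,7S,8R,9S,11S,12R)-9-hydroxy-12-{3-[(2E)-3-iodo-2-methylprop-2-enamido]-2,5-dimethoxyphenyl}-8,12-dimethoxy-3,5,7,11-tetramethyldodec-5-en-1-yn-4-yl carbamate | C/C(=C\I)C(=O)Nc1cc(OC)cc(c1OC)[C@H](OC)[C@@H](C)C[C@H](O)[C@H](OC)[C@@H](C)/C=C(\C)[C@H](OC(N)=O)[C@@H](C)C#C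
F7 | step 16 | [(4E,8S,9R,10E,12S,13R,14S,16S,17R)-14-hydroxy-13,17,20,22-tetramethoxy-4,8,10,12,16-pentamethyl-3-oxo-2-azabicyclo[16.3.1]docosa-1(21),4,10,18(22),19-pentaen-6-yn-9-yl] carbamate | CO[C@@H]1[C@@H](C)/C=C(\C)[C@H](OC(N)=O)[C@@H](C)C#C/C=C(\C)C(=O)Nc2cc(OC)cc(c2OC)[C@H](OC)[C@@H](C)C[C@@H]1O
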